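The runs were computed with made-up constants; noise was put on by code.

Per hour was the unit I wanted first, because the east flask is asked for at a time well past the last reading, and a constant in that unit stands in an exponent there.

| flask | Q | L | time |
|---|---|---|---|
| south-east | 0.600 M |  |  |
| south-west | 0.600 M | 0.300 M |  |
| south | 0.900 M |  |  |
| east | 0.600 M |  | 16 h |

| run | time / h | [L] / M |
|---|---|---|
| south-east run | 0.17 | 0.033 |
| south-east run | 0.53 | 0.077 |
| south-east run | 1.0 | 0.153 |
| south-east run | 1.6 | 0.222 |
| south-east run | 2.3 | 0.271 |
| south-east run | 3.0 | 0.304 |
| south-east run | 3.9 | 0.344 |
| south-west run | 0.17 | 0.316 |
| south-west run | 0.53 | 0.367 |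
| south-west run | 1.0 | 0.407 |
| south-west run | 1.6 | 0.438 |
| south-west run | 2.3 | 0.470 |
| south-west run | 3.0 | 0.484 |
| south-west run | 3.9 | 0.482 |
| south run | 0.17 | 0.026 |
| south run | 0.53 | 0.109 |
| south run | 1.0 | 0.187 |
| south run | 1.6 | 0.270 |
| south run | 2.3 | 0.356 |
| south run | 3.0 | 0.404 |
| south run | 3.9 | 0.455 |

(readings scatter by 0.005 M)

- order of the initial rate in [Q], near the charge of the south-east run, the rate being that where two percent of its Q are L (one fixed amount of L, the same in the runs compared)
- L in the east run at 16 h, as a share of the Q charged
- which of these the readings show (the product decays / two substrates go astray together / the substrate is lost by itself / the product binds the substrate)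

- Overall: Q -> L.
- Constant volume, constant temperature.
- The analysis sees a species whether free or bound.
- An order is taken over about fifteen percent of the charge, up and down.

East has the charge of the south-east run, so I let the south-east readings stand for its early hours and worked with the fraction of L left: L at the last reading, plus the Q unturned then, times the fraction surviving the remaining 12.1 h. Scatter moves the L reading by 1.45 %. The unturned Q is a plain addend, so a miss there counts once. The decay constant, with a scatter of about 0.00911 /h, moves the outcome by 11.0 %, which is more than the share for the L reading, so of these two it was the number to know well.

South-west and south-east were charged with the same Q, so if L leaves its own making alone, the gap between them is what survives of the added L. The last two gaps average 0.159 M at 3.45 h, so I read a loss of 0.184 /h from them, and this share of L lost per hour is the loss constant (a first-order rate constant). Over the stretch it leaves a fraction 0.108. South-east L averaged near 0.222 M, so I estimated that by 3.9 h about 0.159 M had decayed in the south-east run, which by this estimate left about 0.0967 M of Q unturned there and a sum of 0.441 M. My figure for east at 16 h was 7.92 % of the Q charged, and it counts late L as made at 3.9 h.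

The forecast gave order 0.3, 8 % and the product decays, saying of the south-west stall that “formation is balanced by decay”.

The east flask held 10.8 % of the Q charged as L at 16 h, which is 0.0649 M of L, and the order of the initial rate came out at 0.56; the readings show the product decays.

    2 Q ⇌ Q2, settled at all times (31.70 /M)
    Q → L (1.937 /h)
    L → Gu (0.1670 /h)

Set against my estimated sum of 0.441 M, that 0.0649 M is a fraction left of 0.147 over the stretch, larger than the 0.108 my loss constant gave.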